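**Retrosynthetic overview** (ring positions numbered as in shikimic acid: C1 bears CO2Me, C1=C2, C3/C4/C5 oxygenated, C6 is CH2)
- The target is methyl shikimate 3,5-bis[(E)-3-methylpent-2-enoate]. The C3 ester is cut last (regioselective acylation of a 3,4-diol), then the C5 ester with inversion (Mitsunobu on a 5-epi alcohol held as its 3,4-acetonide).
- The all-cis 3,4,5-triol pattern is traced, through ketal migration and face-selective ketone reduction, to a C4 ketone whose O3 and O5 are bridged by an isopropylidene: a 2,4-dioxabicyclo[3.3.1]non-6-en-9-one.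
- Key disconnection (C2–C3 and C6–C5 together): asymmetric [3+3] α,α′-annulation of a chiral enamine of 2,2-dimethyl-1,3-dioxan-5-one (C3–C4–C5) with methyl (Z)-3-bromo-2-(bromomethyl)acrylate (C2=C1(CO2Me)–C6).
- Enabling feature: C4 lies between the two oxygen-bearing carbons C3 and C5, so at the ketone level these are the α and α′ carbons of a dihydroxyacetone ketal (two nucleophilic sites). The ester on C1, conjugated to C1=C2, makes C6 (allylic CH2) and C2 (β-vinylic CH) the two electrophilic ends of one acrylate. The cis O3/O5 ketal makes both α-carbons bridgeheads, so the 4-oxo-enoate can neither enolise nor aromatise.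
- Ring order: dioxanone ring (bought) → carbocycle (key step, the only C–C ring closure) → cis-fused dioxolane (by ketal migration), removed before the last acylation.

Key step: step 5

Remark: the facial sense of the enamine alkylation, and hence the choice of the (2R,5R)-amine, follows from the steric model given in step 5; should the opposite sense be found, the (2S,5S)-amine would be used with no other change.

**Route**

Step 1
Reactants: 1 ethyl but-2-ynoate
Product: 2 ethyl (E)-3-methylpent-2-enoate
Conditions: EtMgBr (2.2 equiv), CuI (1.1 equiv), THF, −40 °C; then 1, −78 °C; MeOH, −78 °C; aq NH4Cl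
Reagents that add atoms: ethylmagnesium bromide (EtMgBr), CC[Mg]Br
Why: syn-carbocupration of an ynoate (organocuprate conjugate addition): ethyl and copper add cis and the vinylcopper is protonated with retention at −78 °C, so ethyl ends trans to the ester (E).

Step 2
Reactants: 2 ethyl (E)-3-methylpent-2-enoate
Product: 3 (E)-3-methylpent-2-enoic acid
Conditions: LiOH·H2O (2 equiv), THF/H2O (3:1), rt; then 1 M HCl to pH 2
Reagents that add atoms: lithium hydroxide (LiOH), [Li+].[OH-]
Why: ester saponification; hydroxide is too weak a base to form the dienolate, so the E alkene should be kept.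

Step 3
Reactants: 4 methyl 2-(bromomethyl)acrylate
Product: 6 methyl (Z)-3-bromo-2-(bromomethyl)acrylate, via tribromide 5 (not isolated)
Conditions: Br2 (1.05 equiv), CH2Cl2, 0 °C → rt; then i-Pr2NEt (1.1 equiv), 0 → 40 °C
Reagents that add atoms: bromine, BrBr
Why: alkene bromination followed by E2 dehydrobromination of the tertiary α-bromo ester (only the CH2Br hydrogens are β) should give the conjugated vinyl bromide, mainly with Br trans to the ester as for 3-bromomethacrylates; the alkene geometry is not carried into the product of step 5.

Step 4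
Reactants: 7 2,2-dimethyl-1,3-dioxan-5-one; 8 (2R,5R)-2,5-dimethylpyrrolidine
Product: 9 (2R,5R)-1-(2,2-dimethyl-4H-1,3-dioxin-5-yl)-2,5-dimethylpyrrolidine (the enamine)
Conditions: 4 Å molecular sieves, toluene, rt → 40 °C; filtered, concentrated, used crude
Reagents that add atoms: none
Why: enamine condensation of a reactive α,α′-dioxygenated ketone under neutral dehydrating conditions that spare the ketal; the C2-symmetric amine gives the same enamine whichever C–N rotamer is populated.

Step 5
Reactants: 9 the enamine; 6 methyl (Z)-3-bromo-2-(bromomethyl)acrylate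
Product: 12 methyl (1S,5R)-3,3-dimethyl-9-oxo-2,4-dioxabicyclo[3.3.1]non-6-ene-7-carboxylate, via monoalkylated enamine 10 (not isolated), via bicyclic iminium bromide 11 (not isolated)
Conditions: 6 (1.0 equiv, added over 2 h), i-Pr2NEt (2.2 equiv), MeCN, −20 °C → rt; then 60 °C; then NaOAc/AcOH buffer (pH 5), H2O, rt
Reagents that add atoms: water, O
Why: Proposed new method: the nucleophilic enamine carbon of 9 displaces the primary allylic bromide of 6 (SN2, first C–C bond, to the future ring CH2), i-Pr2NEt deprotonates the iminium to the less substituted enamine 10 on the other α-carbon, and this carbon adds to the bromine-bearing β-carbon of the now tethered acrylate, after which the ester enolate expels bromide (conjugate addition–elimination, second C–C bond, to the future vinylic CH), giving the conjugated ring alkene directly in iminium 11, which the buffer hydrolyses to 12. The closest known reaction types are the α,α′-annulation of cyclic ketone enamines with 2-(bromomethyl)acrylates to bicyclo[3.3.1]nonan-9-ones, the amine-mediated asymmetric α,α′-annulation of cyclic ketones with nitroallylic acetates, and the face-selective C-alkylation of enamines of C2-symmetric trans-2,5-dimethylpyrrolidine; new are the β-bromo terminus, which ends the cascade by vinylic substitution instead of protonation, and the use of the chiral enamine to desymmetrise 7. The carbocycle closes by a 6-endo-trig addition–elimination in which the tether sits axial on the enamine ring, and this closure also completes the 2,4-dioxabicyclo[3.3.1]nonene. The stereocentre bonded to the ring CH2 (S) is set by the auxiliary, the electrophile entering on the enamine face opposite the pyrrolidine methyl group that lies syn to the reacting carbon, and the allylic stereocentre (R) is set by the ring, because a three-carbon bridge can span the two α-carbons only cis; this second closure runs against the auxiliary's own facial preference, which costs rate but cannot change the outcome. The step needs C-alkylation at CH2Br before any attack at the vinylic carbon (which would lead to the enantiomer), C- over N-alkylation, and ring closure ahead of a second intermolecular alkylation: the primary allylic C–Br is far more reactive than the β-bromoacrylate terminus, the nitrogen is flanked by two methyl groups, the trisubstituted enamine is favoured over the tetrasubstituted one so the first stereocentre is not deprotonated, and both α-carbons of the product are bridgeheads so 12 can neither epimerise nor aromatise.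

Step 6
Reactants: 12 the bicyclic keto ester
Product: 13 methyl (1S,5R,9S)-9-hydroxy-3,3-dimethyl-2,4-dioxabicyclo[3.3.1]non-6-ene-7-carboxylate (OH on the dioxane side, cis to both ring oxygens on the carbocycle)
Conditions: NaBH4 (1.0 equiv), MeOH, −40 °C
Reagents that add atoms: none
Why: borohydride ketone reduction; hydride should add to the carbonyl face lying over the carbocycle, antiperiplanar to the two flanking C–O bonds and away from the oxygen lone pairs (the bias that leads 2-substituted 1,3-dioxan-5-ones to their axial alcohols), which sets C4 with OH cis to O3 and O5, and the enoate should not be touched at this temperature.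

Step 7
Reactants: 13 the bicyclic alcohol
Product: 14 methyl (3aR,7S,7aS)-7-hydroxy-2,2-dimethyl-3a,6,7,7a-tetrahydro-1,3-benzodioxole-5-carboxylate (methyl 3,4-O-isopropylidene-5-epi-shikimate)
Conditions: CSA (5 mol %), dry acetone, rt
Reagents that add atoms: none
Why: acid-catalysed ketal migration (transketalisation) under thermodynamic control: the strained diaxial six-membered ketal reopens and recloses with the cis C4 hydroxyl to a cis-fused dioxolane, expected on the allylic C3/C4 pair because that flattened ring bond best fits the small O–C–C–O torsion of a dioxolane, so only the C5 hydroxyl is left free; no stereocentre changes.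

Step 8
Reactants: 14 methyl 3,4-O-isopropylidene-5-epi-shikimate; 3 (E)-3-methylpent-2-enoic acid
Product: 15 methyl (3aR,7R,7aS)-2,2-dimethyl-7-{[(E)-3-methylpent-2-enoyl]oxy}-3a,6,7,7a-tetrahydro-1,3-benzodioxole-5-carboxylate
Conditions: 3 (1.5 equiv), PPh3 (1.5 equiv), DIAD (1.5 equiv), THF, 0 °C → rt
Reagents that add atoms: none
Why: Mitsunobu esterification: the carboxylate displaces the activated C5 oxygen by SN2 from the face opposite the cis-fused ketal, inverting C5 to the required R configuration while installing the first acyl group.

Step 9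
Reactants: 15 the 5-O-acyl acetonide
Product: 16 methyl (3R,4R,5R)-3,4-dihydroxy-5-{[(E)-3-methylpent-2-enoyl]oxy}cyclohex-1-ene-1-carboxylate (methyl 5-O-acylshikimate; C4 is spatially unchanged, only its descriptor changes with the substituents)
Conditions: TFA/H2O (9:1), 0 °C
Reagents that add atoms: none
Why: acid hydrolysis of the isopropylidene ketal, standard for shikimate 3,4-acetonides; the esters should survive cold aqueous acid and no stereocentre is involved.

Step 10
Reactants: 16 methyl 5-O-acylshikimate; 3 (E)-3-methylpent-2-enoic acid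
Product: 17 methyl (3R,4S,5R)-4-hydroxy-3,5-bis{[(E)-3-methylpent-2-enoyl]oxy}cyclohex-1-ene-1-carboxylate (target, CNP0268575.1)
Conditions: 3 (1.1 equiv), EDC·HCl (1.2 equiv), DMAP (0.1 equiv), CH2Cl2, −20 → 0 °C
Reagents that add atoms: none
Why: Steglich esterification: the allylic C3 hydroxyl should react ahead of the C4 hydroxyl, which is flanked on both sides by oxygen-bearing carbons, one now carrying a bulky ester; neutral carbodiimide activation avoids dienolate or vinylketene formation, so the E alkene should be kept.

**Compound list**
1 | ethyl but-2-ynoate | CC#CC(=O)OCC | starting material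
2 | ethyl (E)-3-methylpent-2-enoate | CC/C(C)=C/C(=O)OCC | intermediate
3 | (E)-3-methylpent-2-enoic acid | CC/C(C)=C/C(=O)O | intermediate
4 | methyl 2-(bromomethyl)acrylate | COC(=O)C(=C)CBr | starting material
5 | methyl 2,3-dibromo-2-(bromomethyl)propanoate | COC(=O)C(Br)(CBr)CBr | intermediate (not isolated)
6 | methyl (Z)-3-bromo-2-(bromomethyl)acrylate | Br/C=C(\CBr)C(=O)OC | intermediate
7 | 2,2-dimethyl-1,3-dioxan-5-one | CC1(C)OCC(=O)CO1 | starting material
8 | (2R,5R)-2,5-dimethylpyrrolidine | C[C@@H]1CC[C@@H](C)N1 | starting material
9 | (2R,5R)-1-(2,2-dimethyl-4H-1,3-dioxin-5-yl)-2,5-dimethylpyrrolidine | C[C@@H]1CC[C@@H](C)N1C1=COC(C)(C)OC1 | intermediate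
10 | methyl (E)-3-bromo-2-{[(4S)-5-[(2R,5R)-2,5-dimethylpyrrolidin-1-yl]-2,2-dimethyl-4H-1,3-dioxin-4-yl]methyl}acrylate | Br/C=C(\C[C@@H]1OC(C)(C)OC=C1N1[C@H](C)CC[C@H]1C)C(=O)OC | intermediate (not isolated)
11 | (2R,5R)-1-[(1S,5R)-7-(methoxycarbonyl)-3,3-dimethyl-2,4-dioxabicyclo[3.3.1]non-6-en-9-ylidene]-2,5-dimethylpyrrolidin-1-ium bromide | CC1(C)O[C@@H]2C=C(C(=O)OC)C[C@H](O1)C2=[N+]1[C@H](C)CC[C@H]1C.[Br-] | intermediate (not isolated)
12 | methyl (1S,5R)-3,3-dimethyl-9-oxo-2,4-dioxabicyclo[3.3.1]non-6-ene-7-carboxylate | CC1(C)O[C@@H]2C=C(C(=O)OC)C[C@H](O1)C2=O | intermediate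
13 | methyl (1S,5R,9S)-9-hydroxy-3,3-dimethyl-2,4-dioxabicyclo[3.3.1]non-6-ene-7-carboxylate | CC1(C)O[C@@H]2C=C(C(=O)OC)C[C@H](O1)[C@@H]2O | intermediate
14 | methyl (3aR,7S,7aS)-7-hydroxy-2,2-dimethyl-3a,6,7,7a-tetrahydro-1,3-benzodioxole-5-carboxylate | CC1(C)O[C@@H]2C=C(C(=O)OC)C[C@H](O)[C@@H]2O1 | intermediate
15 | methyl (3aR,7R,7aS)-2,2-dimethyl-7-{[(E)-3-methylpent-2-enoyl]oxy}-3a,6,7,7a-tetrahydro-1,3-benzodioxole-5-carboxylate | CC1(C)O[C@@H]2C=C(C(=O)OC)C[C@@H](OC(=O)/C=C(\C)CC)[C@@H]2O1 | intermediate
16 | methyl (3R,4R,5R)-3,4-dihydroxy-5-{[(E)-3-methylpent-2-enoyl]oxy}cyclohex-1-ene-1-carboxylate | O[C@@H]1C=C(C(=O)OC)C[C@@H](OC(=O)/C=C(\C)CC)[C@@H]1O | intermediate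
17 | methyl (3R,4S,5R)-4-hydroxy-3,5-bis{[(E)-3-methylpent-2-enoyl]oxy}cyclohex-1-ene-1-carboxylate | CC/C(C)=C/C(=O)O[C@@H]1C=C(C(=O)OC)C[C@@H](OC(=O)/C=C(\C)CC)[C@@H]1O | target

**Step count**
Total steps: 10. Longest linear sequence: 7 steps (7 → 9 → 12 → 13 → 14 → 15 → 16 → 17; the same count from 4).

**Steps most likely to fail**

1. Step 5 (Proposed new method). The hindered chiral enamine may close the second bond too slowly, so that intermolecular bis-alkylation competes. Enantiopurity may also leak if part of the first attack goes to the vinylic carbon. Fallback from 7, returning at 12, in which the two bonds are made in separate, precedented operations: 7 is condensed with (S)-1-amino-2-(methoxymethyl)pyrrolidine to the SAMP hydrazone F1. Deprotonation with t-BuLi (THF, −78 °C) and addition of 6 at −100 °C should give the C-alkylated hydrazone F2 by the established auxiliary-controlled azaenolate alkylation of this dioxanone hydrazone. Saturated aqueous oxalic acid/Et2O should release the (S)-ketone F3. Pyrrolidine/AcOH in MeCN at 60 °C should then close the ring through the less substituted enamine by intramolecular addition–elimination onto the β-bromoacrylate, giving 12.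

2. Step 7. The ketal may reclose on the O4/O5 pair instead of O3/O4, a regiochemical leak that would leave the allylic hydroxyl free. Fallback from 13, returning at 17, which uses that regioisomer and replaces the Mitsunobu inversion by a cyclic sulfate opening: methyl 4,5-O-isopropylidene-5-epi-shikimate F4 is esterified with 3 (EDC·HCl, DMAP) to the 3-O-ester F5. Aqueous TFA should give the cis-4,5-diol F6, and SO2Cl2/pyridine (CH2Cl2, −78 °C) the cyclic sulfate F7. The cesium salt of 3 (from Cs2CO3, DMF, 40 °C) should open it at C5 with inversion, C4 being flanked by two oxygen-bearing carbons, to the cesium 4-O-sulfate F8. Brief aqueous H2SO4/THF hydrolysis of the sulfate monoester should give 17.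

3. Step 8. The activated C5 oxygen may be lost by E2 elimination toward the conjugated cyclohexadiene instead of being displaced by the weakly acidic enoic acid. Fallback from 14, returning at 15, which separates inversion from acyl transfer: Mitsunobu inversion with the more acidic 4-nitrobenzoic acid should give the 5-O-(4-nitrobenzoate) F9. K2CO3/MeOH methanolysis should give methyl 3,4-O-isopropylidene shikimate F10, and Steglich esterification with 3 (EDC·HCl, DMAP) then gives 15.

**Further compounds**
F1 | step 5 | (S)-N-(2,2-dimethyl-1,3-dioxan-5-ylidene)-2-(methoxymethyl)pyrrolidin-1-amine (SAMP hydrazone of 7) | COC[C@@H]1CCCN1N=C1COC(C)(C)OC1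
F2 | step 5 | methyl (E)-3-bromo-2-{[(4S)-5-{[(S)-2-(methoxymethyl)pyrrolidin-1-yl]imino}-2,2-dimethyl-1,3-dioxan-4-yl]methyl}acrylate | COC[C@@H]1CCCN1N=C1COC(C)(C)O[C@H]1C/C(C(=O)OC)=C\Br
F3 | step 5 | methyl (E)-3-bromo-2-{[(4S)-2,2-dimethyl-5-oxo-1,3-dioxan-4-yl]methyl}acrylate | CC1(C)OCC(=O)[C@H](C/C(C(=O)OC)=C\Br)O1
F4 | step 7 | methyl 4,5-O-isopropylidene-5-epi-shikimate (all-cis, free 3-OH) | O[C@@H]1C=C(C(=O)OC)C[C@@H]2OC(C)(C)O[C@H]12
F5 | step 7 | methyl 4,5-O-isopropylidene-3-O-[(E)-3-methylpent-2-enoyl]-5-epi-shikimate | CC/C(C)=C/C(=O)O[C@@H]1C=C(C(=O)OC)C[C@@H]2OC(C)(C)O[C@H]12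
F6 | step 7 | methyl 3-O-[(E)-3-methylpent-2-enoyl]-5-epi-shikimate | CC/C(C)=C/C(=O)O[C@@H]1C=C(C(=O)OC)C[C@H](O)[C@@H]1O
F7 | step 7 | methyl 3-O-[(E)-3-methylpent-2-enoyl]-5-epi-shikimate 4,5-cyclic sulfate | CC/C(C)=C/C(=O)O[C@@H]1C=C(C(=O)OC)C[C@@H]2OS(=O)(=O)O[C@H]12
F8 | step 7 | cesium 4-O-sulfate of 17 | CC/C(C)=C/C(=O)O[C@@H]1C=C(C(=O)OC)C[C@@H](OC(=O)/C=C(\C)CC)[C@@H]1OS(=O)(=O)[O-].[Cs+]
F9 | step 8 | methyl 3,4-O-isopropylidene-5-O-(4-nitrobenzoyl)shikimate | CC1(C)O[C@@H]2C=C(C(=O)OC)C[C@@H](OC(=O)c3ccc(cc3)[N+](=O)[O-])[C@@H]2O1
F10 | step 8 | methyl 3,4-O-isopropylidene shikimate | CC1(C)O[C@@H]2C=C(C(=O)OC)C[C@@H](O)[C@@H]2O1
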